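**Retrosynthetic overview**

- The strategy rests on ring A of the benzil: C1 carries the dione carbon, C2 a free OH and C4 the methyl ether. This is the pattern a 1,1,3-trioxygenated butadiene leaves on an acyl alkyne, with the two oxygens already differentiated.
- Last disconnection: the two MOM ethers on ring B (17 → 18).
- Key disconnection: ring A bonds C1–C2 and C5–C6, by Diels–Alder benzannulation of ketene-acetal diene 14 onto the terminal alkyne of alkynyl dione 11. Ring A is the only ring formed; ring B is bought as resorcinol.
- 11 from ring B: bis-MOM ether, C2 metalation and prenylation, C4 metalation, then one-pot acylation with bis(N-methoxy-N-methylamide) 6 followed by ethynylmagnesium bromide 7.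
- 14 from methyl (E)-3-methoxybut-2-enoate by γ-deprotonation and O-silylation.

Key step: step 5

Assumption: diene 14 is used as the mixture of ketene-acetal geometric isomers that its preparation gives, since this geometry is lost on aromatisation. The target has no stereocentre, and the sp3 centres of intermediates 9, 10 and 15 form without control and are destroyed later.

**Step 1**
Reactants: 1 resorcinol
Product: 2 1,3-bis(methoxymethoxy)benzene
Conditions: NaH, MOMCl, DMF, 0 °C → rt
Reagents that add atoms: chloromethyl methyl ether, COCCl
Why: The bis-phenoxide formed with NaH is alkylated on oxygen by the reactive α-chloro ether (Williamson ether synthesis), giving the bis-MOM ether that later directs both metalations.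

**Step 2**
Reactants: 2 1,3-bis(methoxymethoxy)benzene, 3 prenyl bromide
Product: 5 1,3-bis(methoxymethoxy)-2-(3-methylbut-2-enyl)benzene, via aryllithium 4 (not isolated)
Conditions: n-BuLi, THF, 0 °C → rt; CuI (10 mol %), −30 °C; 3, −30 °C → rt
Reagents that add atoms: none
Why: Directed ortho-metalation takes place at C2, the position flanked and chelated by both MOM ethers, and copper-catalysed SN2 allylation of the aryl metal at the primary carbon of prenyl bromide installs the linear prenyl group.

**Step 3**
Reactants: 5 1,3-bis(methoxymethoxy)-2-(3-methylbut-2-enyl)benzene, 6 N,N'-dimethoxy-N,N'-dimethyloxamide, 7 ethynylmagnesium bromide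
Product: 11 1-[2,4-bis(methoxymethoxy)-3-(3-methylbut-2-enyl)phenyl]but-3-yne-1,2-dione, via aryllithium 8 (not isolated), via lithium hemiaminal mono-adduct 9 (not isolated), via bis-hemiaminal dialkoxide 10 (not isolated)
Conditions: n-BuLi, TMEDA, THF, −20 → 0 °C; cannulate into 6, THF, −78 °C; 7, THF, −78 → 0 °C; pour into cold 1 M aq. HCl/Et2O, 0 °C, separate at once
Reagents that add atoms: none
Why: A second directed ortho-metalation places lithium at C4, the only ring position still ortho to a MOM ether, and two successive Weinreb ketone syntheses on the bis-amide then build the dione, because the first tetrahedral chelate 9 persists and masks the aryl ketone while the alkynyl Grignard reagent adds to the second amide, and both carbonyl groups are released only on the acidic quench, which also protonates the liberated amine before it can add to the ynone.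

**Step 4**
Reactants: 12 methyl (E)-3-methoxybut-2-enoate
Product: 14 1,3-dimethoxy-1-(trimethylsilyloxy)buta-1,3-diene, via lithium dienolate 13 (not isolated)
Conditions: LDA, THF, −78 °C; Me3SiCl, −78 °C → rt; filtration under argon, bulb-to-bulb distillation
Reagents that add atoms: chlorotrimethylsilane, C[Si](C)(C)Cl
Why: LDA removes a γ-proton of the vinylogous ester to give the extended dienolate, which the hard silyl chloride traps on oxygen (kinetic enolate O-silylation) to give the ketene silyl acetal diene.

**Step 5**
Reactants: 11 1-[2,4-bis(methoxymethoxy)-3-(3-methylbut-2-enyl)phenyl]but-3-yne-1,2-dione, 14 1,3-dimethoxy-1-(trimethylsilyloxy)buta-1,3-diene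
Product: 17 licoagrodione 2',4'-bis(methoxymethyl) ether, via cyclohexa-1,4-diene cycloadduct 15 (not isolated), via aryl trimethylsilyl ether 16 (not isolated)
Conditions: 14 (1.5 equiv), toluene, 0 °C → rt, then 40 °C if methanol loss is slow; 5% aq. citric acid/THF, rt
Reagents that add atoms: none
Why: The electron-rich diene 14 and the doubly acyl-activated terminal alkyne of 11 should combine in a normal-electron-demand, strongly asynchronous Diels–Alder reaction in which the CH2 terminus of 14 (largest HOMO coefficient) bonds to the terminal alkyne carbon β to the dione and the acetal carbon then bonds to the acyl-bearing alkyne carbon, giving cyclohexa-1,4-diene 15. Ring A is thereby closed as a six-membered carbocycle by the intermolecular [4+2] cycloaddition itself (ring bonds C5–C6 and C1–C2), and 1,4-elimination of methanol from the acetal carbon and the ring CH2 aromatises 15 to silyl ether 16, whose labile O–Si bond is cut on the mild acidic work-up to leave the C2 phenol hydrogen-bonded to the new ketone. The closest known reaction type is the cycloaddition–aromatisation of 1-alkoxy-1-silyloxy-3-alkoxybutadienes with haloquinones and with acetylenic ketones and esters, which gives 1-hydroxy-3-methoxyarenes. No stereocentre remains, since the acetal carbon of 15 forms as a racemate and is flattened on aromatisation. The step needs regioselectivity, which the matched polarisation of both partners secures by placing the acetal carbon (later C2–OH) beside the acyl carbon C1 and the methoxy group para to it. It also needs chemoselectivity for the alkyne over the dione carbonyls, the MOM acetals and the prenyl olefin, which the absence of any Lewis acid should secure by keeping Mukaiyama-type carbonyl addition slow while the unhindered ynone terminus reacts.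

**Step 6**
Reactants: 17 licoagrodione 2',4'-bis(methoxymethyl) ether
Product: 18 licoagrodione
Conditions: dilute HCl (3 M aq., catalytic to few equiv), MeOH, rt
Reagents that add atoms: none
Why: Acid-catalysed acetal exchange with methanol (MOM ether solvolysis) cleaves both aryl MOM ethers as dimethoxymethane under conditions mild enough to leave the prenyl olefin, the aryl methyl ether and the 1,2-dione untouched.

**Compound list**

1 | resorcinol | Oc1cccc(O)c1 | starting material
2 | 1,3-bis(methoxymethoxy)benzene | COCOc1cccc(OCOC)c1 | intermediate
3 | prenyl bromide (1-bromo-3-methylbut-2-ene) | CC(C)=CCBr | starting material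
4 | [2,6-bis(methoxymethoxy)phenyl]lithium, formed in the flask | [Li]c1c(OCOC)cccc1OCOC | intermediate
5 | 1,3-bis(methoxymethoxy)-2-(3-methylbut-2-enyl)benzene | COCOc1cccc(OCOC)c1CC=C(C)C | intermediate
6 | N,N'-dimethoxy-N,N'-dimethyloxamide | CON(C)C(=O)C(=O)N(C)OC | starting material
7 | ethynylmagnesium bromide (solution in THF) | C#C[Mg]Br | starting material
8 | [2,4-bis(methoxymethoxy)-3-(3-methylbut-2-enyl)phenyl]lithium, formed in the flask | [Li]c1ccc(OCOC)c(CC=C(C)C)c1OCOC | intermediate
9 | lithium hemiaminal alkoxide from 8 and 6 (mono-adduct, racemic, formed in the flask) | CON(C)C(=O)C(O[Li])(N(C)OC)c1ccc(OCOC)c(CC=C(C)C)c1OCOC | intermediate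
10 | lithium bromomagnesium bis-hemiaminal dialkoxide from 9 and 7 (diastereomer mixture, formed in the flask) | C#CC(O[Mg]Br)(N(C)OC)C(O[Li])(N(C)OC)c1ccc(OCOC)c(CC=C(C)C)c1OCOC | intermediate
11 | 1-[2,4-bis(methoxymethoxy)-3-(3-methylbut-2-enyl)phenyl]but-3-yne-1,2-dione | COCOc1ccc(C(=O)C(=O)C#C)c(OCOC)c1CC=C(C)C | intermediate
12 | methyl (E)-3-methoxybut-2-enoate | COC(=O)/C=C(\C)OC | starting material
13 | lithium 1,3-dimethoxybuta-1,3-dien-1-olate, formed in the flask | COC(=C)C=C(OC)O[Li] | intermediate
14 | 1,3-dimethoxy-1-(trimethylsilyloxy)buta-1,3-diene (mixture of ketene-acetal geometric isomers) | COC(=C)C=C(OC)O[Si](C)(C)C | intermediate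
15 | 1-[2,4-bis(methoxymethoxy)-3-(3-methylbut-2-enyl)phenyl]-2-[4,6-dimethoxy-6-(trimethylsilyloxy)cyclohexa-1,4-dien-1-yl]ethane-1,2-dione (racemic, formed in the flask) | COC1=CC(OC)(O[Si](C)(C)C)C(=CC1)C(=O)C(=O)c1ccc(OCOC)c(CC=C(C)C)c1OCOC | intermediate
16 | 1-[2,4-bis(methoxymethoxy)-3-(3-methylbut-2-enyl)phenyl]-2-[4-methoxy-2-(trimethylsilyloxy)phenyl]ethane-1,2-dione, formed in the flask | COc1ccc(C(=O)C(=O)c2ccc(OCOC)c(CC=C(C)C)c2OCOC)c(O[Si](C)(C)C)c1 | intermediate
17 | licoagrodione 2',4'-bis(methoxymethyl) ether, 1-[2,4-bis(methoxymethoxy)-3-(3-methylbut-2-enyl)phenyl]-2-(2-hydroxy-4-methoxyphenyl)ethane-1,2-dione | COc1ccc(C(=O)C(=O)c2ccc(OCOC)c(CC=C(C)C)c2OCOC)c(O)c1 | intermediate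
18 | licoagrodione, 1-[2,4-dihydroxy-3-(3-methylbut-2-enyl)phenyl]-2-(2-hydroxy-4-methoxyphenyl)ethane-1,2-dione | COc1ccc(C(=O)C(=O)c2ccc(O)c(CC=C(C)C)c2O)c(O)c1 | target

**Step count and risks**

Total step count: 6. Longest linear sequence: 5 steps (1, 2, 3, 5, 6); step 4 is a one-step branch that supplies the diene.

Steps most likely to fail:

1. Step 5 (key step). The diene may add to a carbonyl of the 1,2-dione (Mukaiyama-type aldol or hetero-Diels–Alder) instead of the alkyne, the ynedione may oligomerise, or aromatisation may run with loss of trimethylsilanol so that C2 ends as a methyl ether. Fallback: ring A is brought in as an aryl nucleophile instead of being grown. Commercial 2-bromo-5-methoxyphenol is protected (MOMCl, NaH, DMF) as 1-bromo-4-methoxy-2-(methoxymethoxy)benzene F1, and bromine–lithium exchange (n-BuLi, THF, −78 °C) gives [4-methoxy-2-(methoxymethoxy)phenyl]lithium F2. The fallback sets out from compound 5, which is taken through 8 to mono-adduct 9 exactly as in step 3. F2 is then added in place of 7 to give the dilithium bis-hemiaminal dialkoxide F3, and the cold acidic quench collapses it to 1-[2,4-bis(methoxymethoxy)-3-(3-methylbut-2-enyl)phenyl]-2-[4-methoxy-2-(methoxymethoxy)phenyl]ethane-1,2-dione F4. The conditions of step 6 should then remove all three MOM groups, so the route is rejoined at compound 18.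

2. Step 3. The liberated N,O-dimethylhydroxylamine may add in conjugate fashion to the terminal ynedione while 10 collapses, and the unprotected ynedione may oligomerise on isolation; metalation at the benzylic–allylic CH2 of the prenyl chain is a lesser risk. Fallback: the alkyne is carried with a silyl cap and unmasked in a separate operation. The fallback sets out from compound 5, taken through 8 to 9 as before. Trimethylsilylacetylene and n-BuLi (THF, −78 °C) give [(trimethylsilyl)ethynyl]lithium F5, which is added to 9 in place of 7 to form the dilithium bis-hemiaminal dialkoxide F6. Acidic quench gives 1-[2,4-bis(methoxymethoxy)-3-(3-methylbut-2-enyl)phenyl]-4-(trimethylsilyl)but-3-yne-1,2-dione F7, whose β-silyl group shields the ynone terminus so that it can be purified. Protodesilylation with Bu4NF buffered by AcOH (THF, −78 → −20 °C), carried out just before the cycloaddition, returns the route at compound 11.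

3. Step 6. Under protic acid the prenyl olefin may cyclise onto either flanking phenol to give a chroman, or add methanol, and the dione may be trapped as a cyclic methyl ketal by an ortho phenol. Fallback: the MOM groups are removed without Brønsted acid, by silyl transfer and neutral hydrolysis. The fallback sets out from compound 17. Me3SiOTf with 2,2'-bipyridyl (CH2Cl2, 0 °C → rt) should convert both aryl MOM ethers and the free phenol into licoagrodione tris(trimethylsilyl) ether F8, and stirring with water in THF cleaves the three aryl silyl ethers, rejoining the route at compound 18.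

**Further compounds**

F1 | step 5 | 1-bromo-4-methoxy-2-(methoxymethoxy)benzene | COCOc1cc(OC)ccc1Br
F2 | step 5 | [4-methoxy-2-(methoxymethoxy)phenyl]lithium | [Li]c1ccc(OC)cc1OCOC
F3 | step 5 | dilithium bis-hemiaminal dialkoxide from 9 and F2 (diastereomer mixture) | COCOc1cc(OC)ccc1C(O[Li])(N(C)OC)C(O[Li])(N(C)OC)c1ccc(OCOC)c(CC=C(C)C)c1OCOC
F4 | step 5 | 1-[2,4-bis(methoxymethoxy)-3-(3-methylbut-2-enyl)phenyl]-2-[4-methoxy-2-(methoxymethoxy)phenyl]ethane-1,2-dione | COCOc1cc(OC)ccc1C(=O)C(=O)c1ccc(OCOC)c(CC=C(C)C)c1OCOC
F5 | step 3 | [(trimethylsilyl)ethynyl]lithium | [Li]C#C[Si](C)(C)C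
F6 | step 3 | dilithium bis-hemiaminal dialkoxide from 9 and F5 (diastereomer mixture) | C[Si](C)(C)C#CC(O[Li])(N(C)OC)C(O[Li])(N(C)OC)c1ccc(OCOC)c(CC=C(C)C)c1OCOC
F7 | step 3 | 1-[2,4-bis(methoxymethoxy)-3-(3-methylbut-2-enyl)phenyl]-4-(trimethylsilyl)but-3-yne-1,2-dione | COCOc1ccc(C(=O)C(=O)C#C[Si](C)(C)C)c(OCOC)c1CC=C(C)C
F8 | step 6 | licoagrodione tris(trimethylsilyl) ether | COc1ccc(C(=O)C(=O)c2ccc(O[Si](C)(C)C)c(CC=C(C)C)c2O[Si](C)(C)C)c(O[Si](C)(C)C)c1
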